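**Remark (assumption):** the target is taken as the neutral guanidine drawn, so the last step ends with a basic work-up; compounds 1, 8 and 21 are taken as purchasable.

Numbering used below: ring atoms of the target C1 (quaternary), C2 (methyl-bearing sp2), C3 (=CH), C4, C5, C6 (CHMe); chain C1'–C9' counted from the ring. Compounds 6 and 7 carry their own numbering (C1 carbinol, C2, C3, C4), with C3 of 7 becoming C1 of the target, C1 becoming C3 and C4 becoming C6.

## The problem

Agelasidine C is a monocyclic diterpenoid: a cyclohexene ring whose quaternary C1 carries a methyl group and a nine-carbon chain (E-trisubstituted olefins at C3'=C4' and C7'=C8') that ends in an allylic sulfone bound to a 2-guanidinoethyl group. The hard atom is C1. It is fully substituted, it lies between the methyl-bearing sp2 carbon C2 and the methyl-bearing stereocenter C6 (C1 S, C6 R, the two ring methyls cis), and it is joined to the chain through an unactivated CH2–CH2 unit, so the natural chain can be brought in neither as an electrophile for an enolate nor by substitution at the neopentyl-type C1'. Of the two stereocenters only C6 is easy to set alone; it can then control C1, because a reagent that attacks C1 prefers the face away from the C6 methyl, and that is the face on which the chain sits. The ring olefin must end at C2=C3 and nowhere else, and the chain olefins must be E,E, which is better bought with geraniol than made. The feature that opens the problem is that C1 is allylic: C1–C2(Me)=C3H is an allyl unit whose terminus C3 carries only hydrogen, so the olefin can be thought shifted to C1=C2 with an oxygen leaving group on C3, and the C1–C1' bond, the configuration of C1 and the position of the ring olefin can all come from one anti-SN2' substitution. The 1,5-polyene is sensitive to acid (cation–olefin cyclisation), the allylic sulfone to strong base, and the guanidine is strongly basic and polar, so sulfur and nitrogen are introduced last and without any acidic deprotection.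

## Retrosynthesis

**Guanidine and nitrogen.** The C–N bond between the guanidine carbon and the ethyl nitrogen of 26 is cut, giving primary amine 24, which is unmasked from phthalimide 23 by cleaving its two N–C(O) bonds. Carrying a guanidine, free or carbamate-protected, through the route would mean either a strongly basic polar group in every step or an acidic deprotection next to the polyene. The forward steps need only an amidine transfer to a primary amine and a hydrazinolysis, both under neutral to mildly basic conditions.

**C9'–S bond.** Sulfone 23 is cut between C9' and sulfur into allylic bromide 20 and sulfinate salt 22, the latter made by reduction of sulfonyl chloride 21. Against the neighbouring option, a sulfide that is oxidised afterwards, this brings sulfur in at the sulfone oxidation level, so no oxidant meets the three trisubstituted olefins. The forward reaction must be S-alkylation at the primary allylic carbon with retention of the E-olefin. Bromide 20 comes from silyl ether 17 by way of alcohol 18 and mesylate 19.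

**C1–C1' bond (key disconnection).** Compound 17 is cut at the most hindered bond, between the quaternary ring carbon and the chain, as a retro anti-SN2' substitution. This gives allylic picolinate 7 and Grignard reagent 16, which is made from bromide 15. The neighbouring cuts are worse:
- C1'–C2' would need a displacement at, or a carbanion on, a neopentyl carbon.
- C2'–C3' would need a stereodefined 2-metallated alkene.
- C1–CH3 would force the methyl group onto the face of the C6 methyl.

The precursors are much simpler than 17: 7 is a nine-carbon ring ester with one resolved methyl stereocenter and one carbinol stereocenter, and 15 is achiral with both E-olefins in place. The forward step must deliver the chain to the fully substituted γ-carbon, anti to the leaving group.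

**Ring fragment.** Picolinate 7 is cut at the ester C–O bond to carbinol 6, whose C1–H bond comes from reagent-controlled reduction of racemic enone 5. Enone 5 is cut at the two ring–methyl bonds (C3–CH3 by carbonyl addition with transposition, C4–CH3 by enolate methylation) back to vinylogous ester 1 through 3. No short catalytic asymmetric route to the C4 stereocenter was found. The racemate is therefore made in two steps, and the enantioselective reduction, which fixes C1 in both enantiomers, turns the two enantiomers of 5 into separable diastereomers. The forward reduction must be catalyst-controlled at C1, and the cis isomer 6 must be separable.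

**Chain fragment.** Bromide 15 comes from alcohol 14 (C–Br for C–O). Alcohol 14 comes from triene 12 by anti-Markovnikov hydroboration of the terminal vinyl group through borane 13. Triene 12 comes from enal 11 by cutting the C8=C9 olefin (one-carbon ylide), and 11 from geranyl silyl ether 9 by oxidation of its terminal E-methyl group through alcohol 10. Ether 9 is protected geraniol 8. Both E-olefins are bought with 8 and never touched. The only demands are E-selective allylic oxidation and chemoselective hydroboration of a monosubstituted olefin beside two trisubstituted ones.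

## Roads not taken

**Alternative 1:** (the obvious route) cut C1–C1' as an enolate alkylation and C6–CH3 as a conjugate addition. The forward key step is a copper-catalysed asymmetric conjugate addition of a methyl Grignard reagent to 2-methylcyclohex-2-en-1-one A1, with trapping of the regiodefined enolate, trans to the new methyl, by an allyl halide to give (2S,3R)-2,3-dimethyl-2-(prop-2-en-1-yl)cyclohexan-1-one A2. The ketone is then turned into C2(Me)=C3H through its enol triflate, and the allyl group is cut down to aldehyde A3. The stereochemistry is well served, but the tetrasubstituted enolate accepts only activated halides. The natural chain as electrophile would be homoallylic bromide 15, which eliminates or fails to react, so the hindered bond is made to a three-carbon stub with its unsaturation in the wrong place. From A3 the chain must be grown linearly, each E-trisubstituted olefin by its own olefination of imperfect geometry, at a cost of eight or more further steps. The chosen plan makes the same bond with the whole E,E-chain in place and gets the ring olefin from the same event.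

**Alternative 2:** cut C1–C1' by a [3,3]-sigmatropic shift. The forward key step is an Ireland–Claisen rearrangement of ester A6, made from the trans carbinol (1R,4R)-2,3,4-trimethylcyclohex-2-en-1-ol A4 and the twelve-carbon acid A5. The suprafacial shift delivers C1' to the face of the oxygen and gives acid A7 with the right ring configuration. The intramolecular bond formation suits the congested carbon, but three things speak against it:
- The carboxyl group left on C1' must be removed, and radical decarboxylation places a radical on C1' next to the vinyl-substituted quaternary carbon, where a 1,2-vinyl shift through a cyclopropylcarbinyl radical (ring expansion) competes.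
- The rearrangement needs A4, the carbinol epimer that hydride reduction of 5 is expected to disfavour.
- A stereocenter at C1' is made only to be destroyed.

The chosen plan forms the same bond with no atom to remove and uses the carbinol epimer that reduction should give.

**Alternative 3:** cut C1–CH3 instead of C1–C1'. The chain is attached first, by addition of the organolithium from 15 to vinylogous ester 3 and acid transposition to enone A8. Reduction, picolinate formation to A9 and anti-SN2' substitution with a methyl copper reagent would then make the quaternary carbon. The union with the chain becomes an unhindered carbonyl addition and the small nucleophile builds the quaternary center. For the target configuration, however, methyl must enter on the face of the neighbouring C4 methyl, against the substrate bias, and this needs the trans carbinol. The chain is also carried through four linear steps, and the resolution of the ring stereocenter comes after the chain is attached, so half of the chain is lost with it. In the chosen plan the incoming group and the C4 methyl are on opposite faces and the resolution is done on the cheap ring fragment.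

Key step: step 10

## Route

**Step 1**
Reactants: 1 3-ethoxy-2-methylcyclohex-2-en-1-one
Product: 3 (±)-3-ethoxy-2,6-dimethylcyclohex-2-en-1-one, via lithium enolate 2 (not isolated)
Conditions: LiN(iPr)2, THF, −78 °C; MeI, −78 → 0 °C
Reagents that add atoms: iodomethane, CI
Why: Kinetic α'-deprotonation of the vinylogous ester (first half of a Stork–Danheiser sequence) can occur only at C6, and the enolate is methylated there; the new stereocenter is formed racemic and is resolved in step 3.

**Step 2**
Reactants: 3 (±)-3-ethoxy-2,6-dimethylcyclohex-2-en-1-one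
Product: 5 (±)-2,3,4-trimethylcyclohex-2-en-1-one, via tertiary carbinol 4 (not isolated)
Conditions: MeLi, Et2O, −78 → 0 °C; then 1 M HCl, THF, rt
Reagents that add atoms: methyllithium, [Li]C
Why: 1,2-Addition to the vinylogous ester carbonyl followed by acid hydrolysis of the enol ether with loss of the tertiary hydroxyl (Stork–Danheiser 1,3-carbonyl transposition) places the methyl groups on C2, C3 and C4 without regiochemical ambiguity; the methyl-bearing stereocenter is not touched and stays racemic.

**Step 3**
Reactants: 5 (±)-2,3,4-trimethylcyclohex-2-en-1-one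
Product: 6 (1S,4R)-2,3,4-trimethylcyclohex-2-en-1-ol
Conditions: (R)-1-methyl-3,3-diphenyltetrahydro-1H,3H-pyrrolo[1,2-c][1,3,2]oxazaborole (0.2 equiv), BH3·SMe2, THF, −20 °C; MeOH; chromatographic separation of the diastereomers
Reagents that add atoms: none
Why: Corey–Bakshi–Shibata reduction used as a divergent reaction on a racemate: with the substituted alkenyl side as the large group the (R)-catalyst should make C1 S in both enantiomers of 5, so the (4R)-ketone gives the cis alcohol 6 and the (4S)-ketone gives the trans (1S,4S) diastereomer, which is removed. For the (4R)-ketone the catalyst and the expected intrinsic preference (hydride anti to the pseudoaxial C4 methyl) point the same way, and the separation fixes C4 as R.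

**Step 4**
Reactants: 6 (1S,4R)-2,3,4-trimethylcyclohex-2-en-1-ol
Product: 7 (1S,4R)-2,3,4-trimethylcyclohex-2-en-1-yl pyridine-2-carboxylate
Conditions: pyridine-2-carboxylic acid, DCC, 4-(dimethylamino)pyridine (cat.), CH2Cl2, 0 °C → rt
Reagents that add atoms: pyridine-2-carboxylic acid, OC(=O)c1ccccn1
Why: Steglich esterification at oxygen leaves both stereocenters untouched; the picolinate is chosen because its nitrogen and carbonyl chelate magnesium in step 10 and make it a strong, γ-directing leaving group.

**Step 5**
Reactants: 8 geraniol, (2E)-3,7-dimethylocta-2,6-dien-1-ol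
Product: 9 tert-butyl{[(2E)-3,7-dimethylocta-2,6-dien-1-yl]oxy}dimethylsilane
Conditions: TBSCl, imidazole, DMF, rt
Reagents that add atoms: tert-butyldimethylsilyl chloride, C[Si](C)(Cl)C(C)(C)C
Why: Standard silylation; the silyl ether has no acidic proton and is inert to the Grignard and copper reagents of step 10.

**Step 6**
Reactants: 9 tert-butyl{[(2E)-3,7-dimethylocta-2,6-dien-1-yl]oxy}dimethylsilane
Product: 11 (2E,6E)-8-{[tert-butyl(dimethyl)silyl]oxy}-2,6-dimethylocta-2,6-dienal, via allylic alcohol 10 (not isolated)
Conditions: SeO2 (0.1 equiv), t-BuOOH, salicylic acid (0.1 equiv), CH2Cl2, rt; crude product then MnO2, CH2Cl2, rt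
Reagents that add atoms: selenium dioxide, O=[Se]=O (transfers the oxygen atom, catalytic); tert-butyl hydroperoxide, CC(C)(C)OO (terminal source of that oxygen)
Why: Catalytic SeO2 allylic oxidation (ene reaction, then [2,3]-shift) attacks the E-methyl of the electron-rich terminal olefin and gives the E-allylic alcohol, while the C2=C3 olefin is deactivated by its allylic oxygen. MnO2 then brings the crude alcohol and aldehyde mixture to the enal.

**Step 7**
Reactants: 11 (2E,6E)-8-{[tert-butyl(dimethyl)silyl]oxy}-2,6-dimethylocta-2,6-dienal
Product: 12 tert-butyl{[(2E,6E)-3,7-dimethylnona-2,6,8-trien-1-yl]oxy}dimethylsilane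
Conditions: Ph3PCH3Br, n-BuLi, THF, 0 °C; 11, −78 °C → rt
Reagents that add atoms: methyltriphenylphosphonium bromide, [Br-].C[P+](c1ccccc1)(c1ccccc1)c1ccccc1
Why: Wittig methylenation of an enal adds C1' of the target as a terminal vinyl group without touching the geometry of the existing olefins.

**Step 8**
Reactants: 12 tert-butyl{[(2E,6E)-3,7-dimethylnona-2,6,8-trien-1-yl]oxy}dimethylsilane
Product: 14 (3E,7E)-9-{[tert-butyl(dimethyl)silyl]oxy}-3,7-dimethylnona-3,7-dien-1-ol, via alkylborane 13 (not isolated)
Conditions: 9-BBN (0.5 M in THF), 0 °C → rt; then NaOH, 30% H2O2, 0 °C → rt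
Reagents that add atoms: hydrogen peroxide, OO
Why: Hydroboration–oxidation; the bulky borane adds only to the monosubstituted vinyl terminus of the diene, with boron on the terminal carbon, and leaves the trisubstituted olefins alone, as known for terminal 1,3-dienes of terpene type.

**Step 9**
Reactants: 14 (3E,7E)-9-{[tert-butyl(dimethyl)silyl]oxy}-3,7-dimethylnona-3,7-dien-1-ol
Product: 15 {[(2E,6E)-9-bromo-3,7-dimethylnona-2,6-dien-1-yl]oxy}(tert-butyl)dimethylsilane
Conditions: CBr4, PPh3, 2,6-lutidine, CH2Cl2, 0 °C
Reagents that add atoms: carbon tetrabromide, BrC(Br)(Br)Br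
Why: Appel bromination of a primary alcohol under buffered, non-acidic conditions that spare the allylic silyl ether and the olefins.

**Step 10**
Reactants: 15 {[(2E,6E)-9-bromo-3,7-dimethylnona-2,6-dien-1-yl]oxy}(tert-butyl)dimethylsilane; 7 (1S,4R)-2,3,4-trimethylcyclohex-2-en-1-yl pyridine-2-carboxylate
Product: 17 tert-butyl(dimethyl)({(2E,6E)-3,7-dimethyl-9-[(1S,6R)-1,2,6-trimethylcyclohex-2-en-1-yl]nona-2,6-dien-1-yl}oxy)silane, via Grignard reagent 16 (not isolated)
Conditions: Mg, THF, 40 °C (15 → 16, 2 equiv relative to 7); CuBr·SMe2 (1 equiv), THF, −40 °C; 7, −40 → 0 °C; aq. NH4Cl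
Reagents that add atoms: none
Why: Copper-mediated anti-SN2' allylic substitution of a secondary allylic picolinate with a Grignard-derived organocopper reagent, a reaction type established for building quaternary carbons from γ,γ-disubstituted picolinates. The magnesium ion chelated between the pyridine nitrogen and the ester carbonyl of 7 makes the picolinate a strong leaving group and holds the C1–O bond pseudoaxial; the monovalent copper reagent formed from 16 adds oxidatively to C3 on the face opposite to C1–O while the olefin moves to C1=C2, and reductive elimination from the allyl trivalent copper species forms the C3–C1' bond. No ring is closed. The new quaternary stereocenter (C1 of the target) is set by 1,3-chirality transfer from the carbinol carbon of 7: the chain enters anti to the oxygen, hence trans to the C4 methyl that is cis to that oxygen, which gives S at C1 with the two ring methyls cis, and C4 of 7 becomes C6 (R) unchanged. The step needs γ- over α-attack and anti over syn delivery; both rest on the chelated picolinate, α-attack would have to occur at a carbon flanked by the C2 methyl, and the anti face is also the face free of the C4 methyl, so leaving-group control and substrate bias reinforce each other. The ring olefin can appear only at C2=C3 of the target, and the E-olefins and the silyl ether of 16 are inert to the copper reagent. The price is that the γ-carbon is fully substituted, which is why an excess of 16 and warming to 0 °C are planned.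

**Step 11**
Reactants: 17 tert-butyl(dimethyl)({(2E,6E)-3,7-dimethyl-9-[(1S,6R)-1,2,6-trimethylcyclohex-2-en-1-yl]nona-2,6-dien-1-yl}oxy)silane
Product: 18 (2E,6E)-3,7-dimethyl-9-[(1S,6R)-1,2,6-trimethylcyclohex-2-en-1-yl]nona-2,6-dien-1-ol
Conditions: Bu4NF, THF, 0 °C → rt
Reagents that add atoms: none
Why: Fluoride cleavage of the silyl ether, neutral towards the polyene.

**Step 12**
Reactants: 18 (2E,6E)-3,7-dimethyl-9-[(1S,6R)-1,2,6-trimethylcyclohex-2-en-1-yl]nona-2,6-dien-1-ol
Product: 20 (1S,6R)-1-[(3E,7E)-9-bromo-3,7-dimethylnona-3,7-dien-1-yl]-1,2,6-trimethylcyclohex-2-ene, via mesylate 19 (not isolated)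
Conditions: MsCl, Et3N, CH2Cl2, −40 °C; LiBr, THF, −40 → 0 °C; crude bromide used at once
Reagents that add atoms: lithium bromide, [Li+].[Br-]
Why: Mesylation and bromide displacement at the primary allylic carbon, the standard non-acidic preparation of terpenyl bromides, keeps the C7'=C8' olefin E.

**Step 13**
Reactants: 21 2-(1,3-dioxo-1,3-dihydro-2H-isoindol-2-yl)ethane-1-sulfonyl chloride
Product: 22 sodium 2-(1,3-dioxo-1,3-dihydro-2H-isoindol-2-yl)ethane-1-sulfinate
Conditions: Na2SO3, NaHCO3, H2O, 0 °C → rt
Reagents that add atoms: sodium hydrogen carbonate, [Na+].OC([O-])=O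
Why: Sulfite reduction of a sulfonyl chloride is the standard route to sodium sulfinates; low temperature and near-neutral pH are kept to spare the phthalimide.

**Step 14**
Reactants: 20 (1S,6R)-1-[(3E,7E)-9-bromo-3,7-dimethylnona-3,7-dien-1-yl]-1,2,6-trimethylcyclohex-2-ene; 22 sodium 2-(1,3-dioxo-1,3-dihydro-2H-isoindol-2-yl)ethane-1-sulfinate
Product: 23 2-[2-({(2E,6E)-3,7-dimethyl-9-[(1S,6R)-1,2,6-trimethylcyclohex-2-en-1-yl]nona-2,6-dien-1-yl}sulfonyl)ethyl]-1H-isoindole-1,3(2H)-dione
Conditions: DMF, rt
Reagents that add atoms: none
Why: S-Alkylation of a sulfinate by a primary allylic bromide (SN2) gives the sulfone directly, so no oxidant meets the three olefins and the E-geometry is kept.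

**Step 15**
Reactants: 23 2-[2-({(2E,6E)-3,7-dimethyl-9-[(1S,6R)-1,2,6-trimethylcyclohex-2-en-1-yl]nona-2,6-dien-1-yl}sulfonyl)ethyl]-1H-isoindole-1,3(2H)-dione
Product: 24 2-({(2E,6E)-3,7-dimethyl-9-[(1S,6R)-1,2,6-trimethylcyclohex-2-en-1-yl]nona-2,6-dien-1-yl}sulfonyl)ethan-1-amine
Conditions: N2H4·H2O, EtOH, argon, rt → 45 °C
Reagents that add atoms: none
Why: Hydrazinolysis of the phthalimide (Gabriel-type amine release) is neutral to mildly basic and leaves polyene and sulfone alone; argon excludes diimide formation.

**Step 16**
Reactants: 24 2-({(2E,6E)-3,7-dimethyl-9-[(1S,6R)-1,2,6-trimethylcyclohex-2-en-1-yl]nona-2,6-dien-1-yl}sulfonyl)ethan-1-amine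
Product: 26 agelasidine C, 2-[2-({(2E,6E)-3,7-dimethyl-9-[(1S,6R)-1,2,6-trimethylcyclohex-2-en-1-yl]nona-2,6-dien-1-yl}sulfonyl)ethyl]guanidine, via guanidinium chloride 25 (not isolated)
Conditions: 1H-pyrazole-1-carboxamidine hydrochloride, iPr2NEt, DMF, rt; then CHCl3/aq. NaOH, 0 °C
Reagents that add atoms: 1H-pyrazole-1-carboxamidine hydrochloride, Cl.NC(=N)n1cccn1
Why: Amidine transfer from the pyrazole carboxamidine to the primary amine gives the unprotected guanidinium salt directly, so no acidic deprotection is needed; the cold basic wash sets the neutral guanidine free.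

## Compound list

1 | 3-ethoxy-2-methylcyclohex-2-en-1-one | CCOC1=C(C)C(=O)CCC1 | starting material
2 | lithium 5-ethoxy-6-methylcyclohexa-1,5-dien-1-olate | [Li]OC1=CCCC(OCC)=C1C | intermediate
3 | (±)-3-ethoxy-2,6-dimethylcyclohex-2-en-1-one | CCOC1=C(C)C(=O)C(C)CC1 | intermediate
4 | 3-ethoxy-1,2,6-trimethylcyclohex-2-en-1-ol (racemic, both C1 epimers, present as its lithium alkoxide) | CCOC1=C(C)C(C)(O)C(C)CC1 | intermediate
5 | (±)-2,3,4-trimethylcyclohex-2-en-1-one | CC1CCC(=O)C(C)=C1C | intermediate
6 | (1S,4R)-2,3,4-trimethylcyclohex-2-en-1-ol | O[C@H]1CC[C@@H](C)C(C)=C1C | intermediate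
7 | (1S,4R)-2,3,4-trimethylcyclohex-2-en-1-yl pyridine-2-carboxylate | O=C(O[C@H]1CC[C@@H](C)C(C)=C1C)c1ccccn1 | intermediate
8 | geraniol, (2E)-3,7-dimethylocta-2,6-dien-1-ol | CC(C)=CCC/C(C)=C/CO | starting material
9 | tert-butyl{[(2E)-3,7-dimethylocta-2,6-dien-1-yl]oxy}dimethylsilane | CC(C)=CCC/C(C)=C/CO[Si](C)(C)C(C)(C)C | intermediate
10 | (2E,6E)-8-{[tert-butyl(dimethyl)silyl]oxy}-2,6-dimethylocta-2,6-dien-1-ol | OC/C(C)=C/CC/C(C)=C/CO[Si](C)(C)C(C)(C)C | intermediate
11 | (2E,6E)-8-{[tert-butyl(dimethyl)silyl]oxy}-2,6-dimethylocta-2,6-dienal | O=C/C(C)=C/CC/C(C)=C/CO[Si](C)(C)C(C)(C)C | intermediate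
12 | tert-butyl{[(2E,6E)-3,7-dimethylnona-2,6,8-trien-1-yl]oxy}dimethylsilane | C=C/C(C)=C/CC/C(C)=C/CO[Si](C)(C)C(C)(C)C | intermediate
13 | 9-[(3E,7E)-9-{[tert-butyl(dimethyl)silyl]oxy}-3,7-dimethylnona-3,7-dien-1-yl]-9-borabicyclo[3.3.1]nonane | C1CC2CCCC(C1)B2CC/C(C)=C/CC/C(C)=C/CO[Si](C)(C)C(C)(C)C | intermediate
14 | (3E,7E)-9-{[tert-butyl(dimethyl)silyl]oxy}-3,7-dimethylnona-3,7-dien-1-ol | OCC/C(C)=C/CC/C(C)=C/CO[Si](C)(C)C(C)(C)C | intermediate
15 | {[(2E,6E)-9-bromo-3,7-dimethylnona-2,6-dien-1-yl]oxy}(tert-butyl)dimethylsilane | BrCC/C(C)=C/CC/C(C)=C/CO[Si](C)(C)C(C)(C)C | intermediate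
16 | [(3E,7E)-9-{[tert-butyl(dimethyl)silyl]oxy}-3,7-dimethylnona-3,7-dien-1-yl]magnesium bromide | Br[Mg]CC/C(C)=C/CC/C(C)=C/CO[Si](C)(C)C(C)(C)C | intermediate
17 | tert-butyl(dimethyl)({(2E,6E)-3,7-dimethyl-9-[(1S,6R)-1,2,6-trimethylcyclohex-2-en-1-yl]nona-2,6-dien-1-yl}oxy)silane | CC1=CCC[C@@H](C)[C@]1(C)CC/C(C)=C/CC/C(C)=C/CO[Si](C)(C)C(C)(C)C | intermediate
18 | (2E,6E)-3,7-dimethyl-9-[(1S,6R)-1,2,6-trimethylcyclohex-2-en-1-yl]nona-2,6-dien-1-ol | CC1=CCC[C@@H](C)[C@]1(C)CC/C(C)=C/CC/C(C)=C/CO | intermediate
19 | (2E,6E)-3,7-dimethyl-9-[(1S,6R)-1,2,6-trimethylcyclohex-2-en-1-yl]nona-2,6-dien-1-yl methanesulfonate | CC1=CCC[C@@H](C)[C@]1(C)CC/C(C)=C/CC/C(C)=C/COS(C)(=O)=O | intermediate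
20 | (1S,6R)-1-[(3E,7E)-9-bromo-3,7-dimethylnona-3,7-dien-1-yl]-1,2,6-trimethylcyclohex-2-ene | CC1=CCC[C@@H](C)[C@]1(C)CC/C(C)=C/CC/C(C)=C/CBr | intermediate
21 | 2-(1,3-dioxo-1,3-dihydro-2H-isoindol-2-yl)ethane-1-sulfonyl chloride | O=C1c2ccccc2C(=O)N1CCS(=O)(=O)Cl | starting material
22 | sodium 2-(1,3-dioxo-1,3-dihydro-2H-isoindol-2-yl)ethane-1-sulfinate | [Na+].[O-]S(=O)CCN1C(=O)c2ccccc2C1=O | intermediate
23 | 2-[2-({(2E,6E)-3,7-dimethyl-9-[(1S,6R)-1,2,6-trimethylcyclohex-2-en-1-yl]nona-2,6-dien-1-yl}sulfonyl)ethyl]-1H-isoindole-1,3(2H)-dione | CC1=CCC[C@@H](C)[C@]1(C)CC/C(C)=C/CC/C(C)=C/CS(=O)(=O)CCN1C(=O)c2ccccc2C1=O | intermediate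
24 | 2-({(2E,6E)-3,7-dimethyl-9-[(1S,6R)-1,2,6-trimethylcyclohex-2-en-1-yl]nona-2,6-dien-1-yl}sulfonyl)ethan-1-amine | CC1=CCC[C@@H](C)[C@]1(C)CC/C(C)=C/CC/C(C)=C/CS(=O)(=O)CCN | intermediate
25 | N-[2-({(2E,6E)-3,7-dimethyl-9-[(1S,6R)-1,2,6-trimethylcyclohex-2-en-1-yl]nona-2,6-dien-1-yl}sulfonyl)ethyl]guanidinium chloride | CC1=CCC[C@@H](C)[C@]1(C)CC/C(C)=C/CC/C(C)=C/CS(=O)(=O)CCNC(N)=[NH2+].[Cl-] | intermediate
26 | agelasidine C | CC1=CCC[C@@H](C)[C@]1(C)CC/C(C)=C/CC/C(C)=C/CS(=O)(=O)CCN=C(N)N | target

## Step count and risks

Total: 16 steps. Longest linear sequence: 11 steps (8 → 9 → 11 → 12 → 14 → 15 → 17 → 18 → 20 → 23 → 24 → 26; steps 5–12 and 14–16). The ring fragment (steps 1–4) and the sulfinate (step 13) are side branches.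

**Step 10 (key step).** The most likely failure is that the organocopper reagent does not reach the fully substituted C3 of 7, so that substitution at C1, reduction of the picolinate or elimination to a diene takes over; less likely is loss of the anti course. The fallback reverses the polarity of the ring partner and adds the same chain as a conjugate nucleophile. It sets out from 6, which is oxidised (MnO2, CH2Cl2) to (4R)-2,3,4-trimethylcyclohex-2-en-1-one F1. The copper reagent from 16 (CuBr·SMe2, Me3SiCl, THF, −78 → −30 °C) should add 1,4 to F1, anti to the pseudoaxial C4 methyl, and is caught as trimethylsilyl enol ether F2. MeLi releases the lithium enolate, which is triflated with PhNTf2 to enol triflate F3. Palladium-catalysed formate reduction (Pd(OAc)2, PPh3, Bu3N, HCO2H, DMF, 60 °C) replaces the triflate by hydrogen and returns to the route at 17.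

**Step 3.** The most likely failure is incomplete catalyst control in the mismatched enantiomer, which would contaminate 6 with its own enantiomer, or diastereomers that do not separate. The fallback replaces the divergent reduction by an achiral reduction and an enzymatic resolution. It sets out from 5: reduction with NaBH4 and CeCl3·7H2O in MeOH at −40 °C should give mainly racemic cis-2,3,4-trimethylcyclohex-2-en-1-ol F4. Lipase-catalysed acylation (Candida antarctica lipase B, vinyl acetate, tert-butyl methyl ether) should, by the empirical rule for secondary alcohols, convert the (1R)-enantiomer into (1R,4S)-2,3,4-trimethylcyclohex-2-en-1-yl acetate F5 and leave the (1S,4R)-alcohol unreacted, which returns to the route at 6.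

**Step 8.** The most likely failure is loss of regio- or chemoselectivity in the hydroboration of the 1,3-diene (addition at the internal diene carbon to give an allylborane, or a second hydroboration). The fallback homologates by one carbon with a hydroxymethyl anion equivalent instead. It sets out from 10, isolated in step 6 before the MnO2 treatment: Appel bromination (CBr4, PPh3) gives {[(2E,6E)-8-bromo-3,7-dimethylocta-2,6-dien-1-yl]oxy}(tert-butyl)dimethylsilane F6. Coupling with [dimethyl(propan-2-yloxy)silyl]methylmagnesium chloride (CuI cat., THF, 0 °C) gives silane F7, and Tamao oxidation (H2O2, KF, KHCO3, THF/MeOH) returns to the route at 14.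

**Step 14.** The most likely failure is O-alkylation of the ambident sulfinate, whose allylic sulfinate ester would rearrange by a [2,3]-shift to the transposed tertiary sulfone, or decomposition of the labile bromide before it reacts. The fallback builds the C–S bond at the sulfide level. It sets out from 20: alkylation of N-(2-sulfanylethyl)phthalimide (K2CO3, DMF, 0 °C) gives sulfide F8, and oxidation with H2O2 and catalytic (NH4)6Mo7O24·4H2O in EtOH at 0 °C, known for allylic sulfides beside trisubstituted olefins, returns to the route at 23.

## Further compounds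

F1 | step 10 | (4R)-2,3,4-trimethylcyclohex-2-en-1-one | O=C1CC[C@@H](C)C(C)=C1C
F2 | step 10 | tert-butyl(dimethyl)({(2E,6E)-3,7-dimethyl-9-[(1S,6R)-1,2,6-trimethyl-3-(trimethylsilyloxy)cyclohex-2-en-1-yl]nona-2,6-dien-1-yl}oxy)silane | CC1=C(O[Si](C)(C)C)CC[C@@H](C)[C@]1(C)CC/C(C)=C/CC/C(C)=C/CO[Si](C)(C)C(C)(C)C
F3 | step 10 | (3S,4R)-3-[(3E,7E)-9-{[tert-butyl(dimethyl)silyl]oxy}-3,7-dimethylnona-3,7-dien-1-yl]-2,3,4-trimethylcyclohex-1-en-1-yl trifluoromethanesulfonate | CC1=C(OS(=O)(=O)C(F)(F)F)CC[C@@H](C)[C@]1(C)CC/C(C)=C/CC/C(C)=C/CO[Si](C)(C)C(C)(C)C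
F4 | step 3 | rac-(1S,4R)-2,3,4-trimethylcyclohex-2-en-1-ol (racemic cis alcohol, relative configuration shown) | O[C@H]1CC[C@@H](C)C(C)=C1C
F5 | step 3 | (1R,4S)-2,3,4-trimethylcyclohex-2-en-1-yl acetate | CC(=O)O[C@@H]1CC[C@H](C)C(C)=C1C
F6 | step 8 | {[(2E,6E)-8-bromo-3,7-dimethylocta-2,6-dien-1-yl]oxy}(tert-butyl)dimethylsilane | BrC/C(C)=C/CC/C(C)=C/CO[Si](C)(C)C(C)(C)C
F7 | step 8 | tert-butyl{[(2E,6E)-9-[dimethyl(propan-2-yloxy)silyl]-3,7-dimethylnona-2,6-dien-1-yl]oxy}dimethylsilane | CC(C)O[Si](C)(C)CC/C(C)=C/CC/C(C)=C/CO[Si](C)(C)C(C)(C)C
F8 | step 14 | 2-[2-({(2E,6E)-3,7-dimethyl-9-[(1S,6R)-1,2,6-trimethylcyclohex-2-en-1-yl]nona-2,6-dien-1-yl}sulfanyl)ethyl]-1H-isoindole-1,3(2H)-dione | CC1=CCC[C@@H](C)[C@]1(C)CC/C(C)=C/CC/C(C)=C/CSCCN1C(=O)c2ccccc2C1=O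
A1 | alternative 1 | 2-methylcyclohex-2-en-1-one | CC1=CCCCC1=O
A2 | alternative 1 | (2S,3R)-2,3-dimethyl-2-(prop-2-en-1-yl)cyclohexan-1-one | O=C1CCC[C@@H](C)[C@]1(C)CC=C
A3 | alternative 1 | [(1S,6R)-1,2,6-trimethylcyclohex-2-en-1-yl]acetaldehyde | CC1=CCC[C@@H](C)[C@]1(C)CC=O
A4 | alternative 2 | (1R,4R)-2,3,4-trimethylcyclohex-2-en-1-ol | O[C@@H]1CC[C@@H](C)C(C)=C1C
A5 | alternative 2 | (4E,8E)-10-{[tert-butyl(dimethyl)silyl]oxy}-4,8-dimethyldeca-4,8-dienoic acid | OC(=O)CC/C(C)=C/CC/C(C)=C/CO[Si](C)(C)C(C)(C)C
A6 | alternative 2 | (1R,4R)-2,3,4-trimethylcyclohex-2-en-1-yl (4E,8E)-10-{[tert-butyl(dimethyl)silyl]oxy}-4,8-dimethyldeca-4,8-dienoate | O=C(CC/C(C)=C/CC/C(C)=C/CO[Si](C)(C)C(C)(C)C)O[C@@H]1CC[C@@H](C)C(C)=C1C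
A7 | alternative 2 | (4E,8E)-10-{[tert-butyl(dimethyl)silyl]oxy}-4,8-dimethyl-2-[(1R,6R)-1,2,6-trimethylcyclohex-2-en-1-yl]deca-4,8-dienoic acid (C2 epimers; ring configuration as in 17, the descriptor of the quaternary carbon changes with the carboxyl group) | CC1=CCC[C@@H](C)[C@]1(C)C(C(O)=O)C/C(C)=C/CC/C(C)=C/CO[Si](C)(C)C(C)(C)C
A8 | alternative 3 | (4R)-3-[(3E,7E)-9-{[tert-butyl(dimethyl)silyl]oxy}-3,7-dimethylnona-3,7-dien-1-yl]-2,4-dimethylcyclohex-2-en-1-one | O=C1CC[C@@H](C)C(CC/C(C)=C/CC/C(C)=C/CO[Si](C)(C)C(C)(C)C)=C1C
A9 | alternative 3 | (1R,4R)-3-[(3E,7E)-9-{[tert-butyl(dimethyl)silyl]oxy}-3,7-dimethylnona-3,7-dien-1-yl]-2,4-dimethylcyclohex-2-en-1-yl pyridine-2-carboxylate | O=C(O[C@@H]1CC[C@@H](C)C(CC/C(C)=C/CC/C(C)=C/CO[Si](C)(C)C(C)(C)C)=C1C)c1ccccn1
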